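The hardest ether of the hexamer, between C6 of ring E and C1 of ring F, is not made by coupling; ring F is instead cut at C2–C3 and C1–C6. The feature used is the oxygen pattern of ring F: ether oxygen on C1 and hydroxyl on C3 in a 1,3-relationship, with C4 and C5 oxygenated next to C3, as in a resorcinol monoether. One thermal operation joins racemic 3,4-dimethoxycyclobutenone and the ethynyl ether of a ring E phenol (benzyl on the C1 oxygen, methoxy on C3–C5) and delivers ring F as a phenol. Rings D, C, B and A follow by repeated copper-catalysed etherification and Dakin oxidation; sixteen methyl ethers are cleaved last.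

Key step: step 9

Remark: rings are lettered A (2,4,6-trihydroxyphenoxy end) to F, and rings B–F are numbered from the carbon whose ether oxygen points towards ring A; the two bromo aldehydes, the iodoarene and dimethyl squarate used below are assumed to be purchasable.

Step 1
Reactants: 1 3,4,5-trimethoxyphenol
Product: 2 5-(benzyloxy)-1,2,3-trimethoxybenzene
Conditions: BnBr, K2CO3, DMF, rt
Reagents that add atoms: benzyl bromide BrCc1ccccc1
Why: Williamson ether synthesis on an unhindered phenoxide should be clean and installs the one group that can later be removed beside methyl and diaryl ethers.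

Step 2
Reactants: 2 5-(benzyloxy)-1,2,3-trimethoxybenzene
Product: 4 6-(benzyloxy)-2,3,4-trimethoxybenzaldehyde, via iminium salt 3 (not isolated)
Conditions: POCl3, DMF, 0 °C to 60 °C; then H2O
Reagents that add atoms: N,N-dimethylformamide CN(C)C=O; water O
Why: Vilsmeier–Haack formylation can only take place at the two equivalent free positions, each ortho and para to ether oxygens, so a single aldehyde should result.

Step 3
Reactants: 4 6-(benzyloxy)-2,3,4-trimethoxybenzaldehyde
Product: 6 6-(benzyloxy)-2,3,4-trimethoxyphenol, via aryl formate 5 (not isolated)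
Conditions: mCPBA, CH2Cl2, 0 °C to rt; then K2CO3 (cat.), MeOH, rt
Reagents that add atoms: 3-chloroperoxybenzoic acid O=C(OO)c1cccc(Cl)c1
Why: Dakin oxidation in its Baeyer–Villiger form should proceed by migration of the very electron-rich aryl group, and methanolysis of the formate frees the phenol.

Step 4
Reactants: 6 6-(benzyloxy)-2,3,4-trimethoxyphenol; 7 trichloroethylene
Product: 9 1-(benzyloxy)-2-{[(E)-1,2-dichloroethenyl]oxy}-3,4,5-trimethoxybenzene, via dichloroacetylene 8 (not isolated)
Conditions: K2CO3, DMF, 70 °C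
Reagents that add atoms: none
Why: Nucleophilic addition of the phenoxide to dichloroacetylene, released from 7 by base-induced loss of HCl, is the standard first stage of aryl ynol ether synthesis and should give the (E)-dichlorovinyl ether by anti addition.

Step 5
Reactants: 9 1-(benzyloxy)-2-{[(E)-1,2-dichloroethenyl]oxy}-3,4,5-trimethoxybenzene
Product: 12 1-(benzyloxy)-2-(ethynyloxy)-3,4,5-trimethoxybenzene, via chloroalkynyl ether 10 (not isolated), via lithium acetylide 11 (not isolated)
Conditions: n-BuLi (2.2 equiv), THF, −78 °C to −40 °C; then H2O, −78 °C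
Reagents that add atoms: none
Why: Dehydrochlorination followed by chlorine–lithium exchange (elimination and halogen–metal exchange) should give the lithium acetylide, which water protonates to the terminal ynol ether; benzyl and methyl ethers tolerate n-BuLi at this temperature.

Step 6
Reactants: 13 dimethyl squarate
Product: 15 3-methoxycyclobut-3-ene-1,2-dione, via hydroxy ketone 14 (not isolated)
Conditions: LiAlH(OtBu)3, THF, −78 °C; then 6 M HCl, CH2Cl2, rt
Reagents that add atoms: none
Why: Chemoselective 1,2-reduction of one squarate carbonyl followed by acid-promoted allylic transposition with loss of methanol is the established route from squaric esters to semisquaric esters.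

Step 7
Reactants: 15 3-methoxycyclobut-3-ene-1,2-dione
Product: 16 4-hydroxy-3-methoxycyclobut-2-en-1-one (racemic)
Conditions: LiAlH(OtBu)3 (1.0 equiv), THF, −78 °C; then H2O
Reagents that add atoms: none
Why: Regioselective 1,2-reduction, in which the hydride should attack the ketone-like carbonyl next to the methoxy-bearing carbon and spare the vinylogous ester carbonyl, as carbon nucleophiles do with semisquaric esters; the new stereocentre forms as a racemate and is destroyed in step 9.

Step 8
Reactants: 16 4-hydroxy-3-methoxycyclobut-2-en-1-one (racemic)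
Product: 17 3,4-dimethoxycyclobut-2-en-1-one (racemic)
Conditions: MeI, Ag2O, CH2Cl2, rt, dark
Reagents that add atoms: iodomethane CI
Why: Purdie methylation etherifies the secondary alcohol under neutral conditions, which the strained, base-sensitive ketone should survive.

Step 9
Reactants: 12 1-(benzyloxy)-2-(ethynyloxy)-3,4,5-trimethoxybenzene; 17 3,4-dimethoxycyclobut-2-en-1-one (racemic)
Product: 22 5-[6-(benzyloxy)-2,3,4-trimethoxyphenoxy]-2,3-dimethoxyphenol, via vinylketene 18 (not isolated), via vinylcyclobutenone 19 (not isolated), via dienylketene 20 (not isolated), via cyclohexadienone 21 (not isolated)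
Conditions: 17 (1.5 equiv), toluene, 80 °C then 110 °C, Ar; then K2CO3 (cat.), MeOH, rt
Reagents that add atoms: none
Why: Heating opens cyclobutenone 17 by 4π electrocyclic cleavage with the C4 methoxy group turning outward to give vinylketene 18, whose electrophilic carbonyl carbon is attacked by the nucleophilic CH terminus of ynol ether 12 in a [2+2] cycloaddition that forms the future C2–C3 and C1–C6 bonds of ring F (19). A second 4π opening of 19 gives dienylketene 20, and ring F is closed by thermal 6π electrocyclisation (disrotatory, six-membered ring, bond C3–C4) to dienone 21, which enolises to phenol 22. The closest known reaction type is the Danheiser benzannulation of cyclobutenones with alkoxy- and silyloxyalkynes to resorcinol monoethers; here the alkynyl ether is an aryl ether and the cyclobutenone carries two alkoxy groups. No stereocentre is set, because the racemic sp3 carbons of 17, 19 and 21 all end as sp2 carbons of the arene. The selectivity needed is regiochemical, aryloxy meta to the new hydroxyl, and it is secured by the polarisation of the ynol ether, whose oxygen-bearing carbon must bond to the ketene α-carbon. Benzyl and methyl ethers are inert under these neutral conditions, and the basic methanol treatment returns any phenol acylated by excess ketene.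

Step 10
Reactants: 22 5-[6-(benzyloxy)-2,3,4-trimethoxyphenoxy]-2,3-dimethoxyphenol
Product: 23 1-(benzyloxy)-3,4,5-trimethoxy-2-(3,4,5-trimethoxyphenoxy)benzene
Conditions: MeI, K2CO3, DMF, rt
Reagents that add atoms: iodomethane CI
Why: Williamson ether synthesis on the unhindered ring F phenol should be clean and completes the trimethoxy pattern of ring F.

Step 11
Reactants: 23 1-(benzyloxy)-3,4,5-trimethoxy-2-(3,4,5-trimethoxyphenoxy)benzene
Product: 24 3,4,5-trimethoxy-2-(3,4,5-trimethoxyphenoxy)phenol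
Conditions: H2 (1 atm), Pd/C, EtOAc–MeOH, rt
Reagents that add atoms: none
Why: Catalytic hydrogenolysis removes the benzyl ether selectively, since aryl methyl and diaryl ethers are inert to H2 over Pd/C.

Step 12
Reactants: 24 3,4,5-trimethoxy-2-(3,4,5-trimethoxyphenoxy)phenol; 25 4-bromo-3,5-dimethoxybenzaldehyde
Product: 26 3,5-dimethoxy-4-[3,4,5-trimethoxy-2-(3,4,5-trimethoxyphenoxy)phenoxy]benzaldehyde (ring D–E–F aldehyde)
Conditions: CuI (20 mol%), picolinic acid (40 mol%), K3PO4, DMSO, 100 °C
Reagents that add atoms: none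
Why: Ullmann-type copper-catalysed diaryl ether synthesis, in which the para-formyl group of 25 activates its doubly ortho-substituted C–Br bond towards the phenoxide of 24 and the picolinic acid system is one known to tolerate hindered partners.

Step 13
Reactants: 26 ring D–E–F aldehyde
Product: 28 3,5-dimethoxy-4-[3,4,5-trimethoxy-2-(3,4,5-trimethoxyphenoxy)phenoxy]phenol (ring D–E–F phenol), via aryl formate 27 (not isolated)
Conditions: mCPBA, CH2Cl2, 0 °C to rt; then K2CO3 (cat.), MeOH, rt
Reagents that add atoms: 3-chloroperoxybenzoic acid O=C(OO)c1cccc(Cl)c1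
Why: Dakin oxidation in its Baeyer–Villiger form, in which the aryl group bearing the para-aryloxy donor migrates to give formate 27 and mild methanolysis releases the unhindered ring D phenol.

Step 14
Reactants: 28 ring D–E–F phenol; 29 2-bromo-3,4,5-trimethoxybenzaldehyde
Product: 30 2-{3,5-dimethoxy-4-[3,4,5-trimethoxy-2-(3,4,5-trimethoxyphenoxy)phenoxy]phenoxy}-3,4,5-trimethoxybenzaldehyde (ring C–D–E–F aldehyde)
Conditions: CuI (20 mol%), picolinic acid (40 mol%), K3PO4, DMSO, 90 °C
Reagents that add atoms: none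
Why: Ullmann-type copper-catalysed diaryl ether synthesis between an unhindered phenol and a bromide activated by its ortho-formyl group, a combination well precedented for 2-bromo benzaldehydes and benzoates.

Step 15
Reactants: 30 ring C–D–E–F aldehyde
Product: 32 2-{3,5-dimethoxy-4-[3,4,5-trimethoxy-2-(3,4,5-trimethoxyphenoxy)phenoxy]phenoxy}-3,4,5-trimethoxyphenol (ring C–D–E–F phenol), via aryl formate 31 (not isolated)
Conditions: mCPBA, CH2Cl2, 0 °C to rt; then K2CO3 (cat.), MeOH, rt
Reagents that add atoms: 3-chloroperoxybenzoic acid O=C(OO)c1cccc(Cl)c1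
Why: Dakin oxidation (Baeyer–Villiger form) is favoured here by the ortho-aryloxy and para-methoxy donors on the migrating ring, and methanolysis frees the ring C phenol.

Step 16
Reactants: 32 ring C–D–E–F phenol; 25 4-bromo-3,5-dimethoxybenzaldehyde
Product: 33 4-(2-{3,5-dimethoxy-4-[3,4,5-trimethoxy-2-(3,4,5-trimethoxyphenoxy)phenoxy]phenoxy}-3,4,5-trimethoxyphenoxy)-3,5-dimethoxybenzaldehyde (ring B–C–D–E–F aldehyde)
Conditions: CuI (20 mol%), picolinic acid (40 mol%), K3PO4, DMSO, 100 °C
Reagents that add atoms: none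
Why: The Ullmann-type coupling of step 12 is repeated on the ring C phenol, again with the para-formyl group of 25 activating the hindered C–Br bond.

Step 17
Reactants: 33 ring B–C–D–E–F aldehyde
Product: 35 4-(2-{3,5-dimethoxy-4-[3,4,5-trimethoxy-2-(3,4,5-trimethoxyphenoxy)phenoxy]phenoxy}-3,4,5-trimethoxyphenoxy)-3,5-dimethoxyphenol (ring B–C–D–E–F phenol), via aryl formate 34 (not isolated)
Conditions: mCPBA, CH2Cl2, 0 °C to rt; then K2CO3 (cat.), MeOH, rt
Reagents that add atoms: 3-chloroperoxybenzoic acid O=C(OO)c1cccc(Cl)c1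
Why: Dakin oxidation as in step 13 should convert the ring B aldehyde into the unhindered ring B phenol.

Step 18
Reactants: 35 ring B–C–D–E–F phenol; 36 2-iodo-1,3,5-trimethoxybenzene
Product: 37 hexadeca-O-methyl ether of the target (permethylated hexamer A–F)
Conditions: CuI (20 mol%), picolinic acid (40 mol%), K3PO4, DMSO, 110 °C
Reagents that add atoms: none
Why: Ullmann-type copper-catalysed etherification of an unhindered phenol with 2-iodo-1,3,5-trimethoxybenzene is the classical way to attach a 2,4,6-trimethoxyphenyl ring to an aryl oxygen.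

Step 19
Reactants: 37 hexadeca-O-methyl ether of the target
Product: 38 target CNP0114537.0 (hexadecaphenol)
Conditions: BBr3 (excess), CH2Cl2, −78 °C to rt; then H2O, 0 °C, under Ar
Reagents that add atoms: none
Why: Lewis-acid ether cleavage, in which BBr3 demethylates aryl methyl ethers by bromide attack on the O-methyl carbon of the borane adduct while diaryl ether bonds stay intact, so all sixteen hydroxyls should be released in one operation.

Compound list
1 | 3,4,5-trimethoxyphenol | COc1cc(O)cc(OC)c1OC | starting material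
2 | 5-(benzyloxy)-1,2,3-trimethoxybenzene | COc1cc(OCc2ccccc2)cc(OC)c1OC | intermediate
3 | N-{[6-(benzyloxy)-2,3,4-trimethoxyphenyl]methylidene}-N-methylmethanaminium chloride (iminium salt) | C[N+](C)=Cc1c(OCc2ccccc2)cc(OC)c(OC)c1OC.[Cl-] | intermediate
4 | 6-(benzyloxy)-2,3,4-trimethoxybenzaldehyde | O=Cc1c(OCc2ccccc2)cc(OC)c(OC)c1OC | intermediate
5 | 6-(benzyloxy)-2,3,4-trimethoxyphenyl formate | O=COc1c(OCc2ccccc2)cc(OC)c(OC)c1OC | intermediate
6 | 6-(benzyloxy)-2,3,4-trimethoxyphenol | Oc1c(OCc2ccccc2)cc(OC)c(OC)c1OC | intermediate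
7 | trichloroethylene | ClC=C(Cl)Cl | starting material
8 | dichloroacetylene | ClC#CCl | intermediate
9 | 1-(benzyloxy)-2-{[(E)-1,2-dichloroethenyl]oxy}-3,4,5-trimethoxybenzene | Cl/C=C(/Cl)Oc1c(OCc2ccccc2)cc(OC)c(OC)c1OC | intermediate
10 | 1-(benzyloxy)-2-[(chloroethynyl)oxy]-3,4,5-trimethoxybenzene | ClC#COc1c(OCc2ccccc2)cc(OC)c(OC)c1OC | intermediate
11 | lithium [6-(benzyloxy)-2,3,4-trimethoxyphenoxy]ethynide | [Li]C#COc1c(OCc2ccccc2)cc(OC)c(OC)c1OC | intermediate
12 | 1-(benzyloxy)-2-(ethynyloxy)-3,4,5-trimethoxybenzene | C#COc1c(OCc2ccccc2)cc(OC)c(OC)c1OC | intermediate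
13 | dimethyl squarate (3,4-dimethoxycyclobut-3-ene-1,2-dione) | COC1=C(OC)C(=O)C1=O | starting material
14 | 4-hydroxy-2,3-dimethoxycyclobut-2-en-1-one (racemic) | COC1=C(OC)C(=O)C1O | intermediate
15 | 3-methoxycyclobut-3-ene-1,2-dione (methyl semisquarate) | COC1=CC(=O)C1=O | intermediate
16 | 4-hydroxy-3-methoxycyclobut-2-en-1-one (racemic) | COC1=CC(=O)C1O | intermediate
17 | 3,4-dimethoxycyclobut-2-en-1-one (racemic) | COC1=CC(=O)C1OC | intermediate
18 | (3Z)-3,4-dimethoxybuta-1,3-dien-1-one (vinylketene) | O=C=C/C(OC)=C/OC | intermediate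
19 | 3-[6-(benzyloxy)-2,3,4-trimethoxyphenoxy]-4-[(Z)-1,2-dimethoxyethenyl]cyclobut-2-en-1-one (racemic) | O=C1C=C(Oc2c(OCc3ccccc3)cc(OC)c(OC)c2OC)C1/C(OC)=C/OC | intermediate
20 | (3E,5Z)-3-[6-(benzyloxy)-2,3,4-trimethoxyphenoxy]-5,6-dimethoxyhexa-1,3,5-trien-1-one (dienylketene) | O=C=C/C(Oc1c(OCc2ccccc2)cc(OC)c(OC)c1OC)=C\C(OC)=C\OC | intermediate
21 | 3-[6-(benzyloxy)-2,3,4-trimethoxyphenoxy]-5,6-dimethoxycyclohexa-2,4-dien-1-one (racemic) | O=C1C=C(Oc2c(OCc3ccccc3)cc(OC)c(OC)c2OC)C=C(OC)C1OC | intermediate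
22 | 5-[6-(benzyloxy)-2,3,4-trimethoxyphenoxy]-2,3-dimethoxyphenol | COc1cc(Oc2c(OCc3ccccc3)cc(OC)c(OC)c2OC)cc(O)c1OC | intermediate
23 | 1-(benzyloxy)-3,4,5-trimethoxy-2-(3,4,5-trimethoxyphenoxy)benzene | COc1cc(Oc2c(OCc3ccccc3)cc(OC)c(OC)c2OC)cc(OC)c1OC | intermediate
24 | 3,4,5-trimethoxy-2-(3,4,5-trimethoxyphenoxy)phenol | COc1cc(Oc2c(O)cc(OC)c(OC)c2OC)cc(OC)c1OC | intermediate
25 | 4-bromo-3,5-dimethoxybenzaldehyde | O=Cc1cc(OC)c(Br)c(OC)c1 | starting material
26 | 3,5-dimethoxy-4-[3,4,5-trimethoxy-2-(3,4,5-trimethoxyphenoxy)phenoxy]benzaldehyde | O=Cc1cc(OC)c(Oc2cc(OC)c(OC)c(OC)c2Oc3cc(OC)c(OC)c(OC)c3)c(OC)c1 | intermediate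
27 | 3,5-dimethoxy-4-[3,4,5-trimethoxy-2-(3,4,5-trimethoxyphenoxy)phenoxy]phenyl formate | O=COc1cc(OC)c(Oc2cc(OC)c(OC)c(OC)c2Oc3cc(OC)c(OC)c(OC)c3)c(OC)c1 | intermediate
28 | 3,5-dimethoxy-4-[3,4,5-trimethoxy-2-(3,4,5-trimethoxyphenoxy)phenoxy]phenol | Oc1cc(OC)c(Oc2cc(OC)c(OC)c(OC)c2Oc3cc(OC)c(OC)c(OC)c3)c(OC)c1 | intermediate
29 | 2-bromo-3,4,5-trimethoxybenzaldehyde | O=Cc1cc(OC)c(OC)c(OC)c1Br | starting material
30 | 2-{3,5-dimethoxy-4-[3,4,5-trimethoxy-2-(3,4,5-trimethoxyphenoxy)phenoxy]phenoxy}-3,4,5-trimethoxybenzaldehyde | O=Cc1cc(OC)c(OC)c(OC)c1Oc2cc(OC)c(Oc3cc(OC)c(OC)c(OC)c3Oc4cc(OC)c(OC)c(OC)c4)c(OC)c2 | intermediate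
31 | 2-{3,5-dimethoxy-4-[3,4,5-trimethoxy-2-(3,4,5-trimethoxyphenoxy)phenoxy]phenoxy}-3,4,5-trimethoxyphenyl formate | O=COc1cc(OC)c(OC)c(OC)c1Oc2cc(OC)c(Oc3cc(OC)c(OC)c(OC)c3Oc4cc(OC)c(OC)c(OC)c4)c(OC)c2 | intermediate
32 | 2-{3,5-dimethoxy-4-[3,4,5-trimethoxy-2-(3,4,5-trimethoxyphenoxy)phenoxy]phenoxy}-3,4,5-trimethoxyphenol | Oc1cc(OC)c(OC)c(OC)c1Oc2cc(OC)c(Oc3cc(OC)c(OC)c(OC)c3Oc4cc(OC)c(OC)c(OC)c4)c(OC)c2 | intermediate
33 | 4-(2-{3,5-dimethoxy-4-[3,4,5-trimethoxy-2-(3,4,5-trimethoxyphenoxy)phenoxy]phenoxy}-3,4,5-trimethoxyphenoxy)-3,5-dimethoxybenzaldehyde | O=Cc1cc(OC)c(Oc2cc(OC)c(OC)c(OC)c2Oc3cc(OC)c(Oc4cc(OC)c(OC)c(OC)c4Oc5cc(OC)c(OC)c(OC)c5)c(OC)c3)c(OC)c1 | intermediate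
34 | 4-(2-{3,5-dimethoxy-4-[3,4,5-trimethoxy-2-(3,4,5-trimethoxyphenoxy)phenoxy]phenoxy}-3,4,5-trimethoxyphenoxy)-3,5-dimethoxyphenyl formate | O=COc1cc(OC)c(Oc2cc(OC)c(OC)c(OC)c2Oc3cc(OC)c(Oc4cc(OC)c(OC)c(OC)c4Oc5cc(OC)c(OC)c(OC)c5)c(OC)c3)c(OC)c1 | intermediate
35 | 4-(2-{3,5-dimethoxy-4-[3,4,5-trimethoxy-2-(3,4,5-trimethoxyphenoxy)phenoxy]phenoxy}-3,4,5-trimethoxyphenoxy)-3,5-dimethoxyphenol | Oc1cc(OC)c(Oc2cc(OC)c(OC)c(OC)c2Oc3cc(OC)c(Oc4cc(OC)c(OC)c(OC)c4Oc5cc(OC)c(OC)c(OC)c5)c(OC)c3)c(OC)c1 | intermediate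
36 | 2-iodo-1,3,5-trimethoxybenzene | COc1cc(OC)c(I)c(OC)c1 | starting material
37 | 1,3,5-trimethoxy-2-[4-(2-{3,5-dimethoxy-4-[3,4,5-trimethoxy-2-(3,4,5-trimethoxyphenoxy)phenoxy]phenoxy}-3,4,5-trimethoxyphenoxy)-3,5-dimethoxyphenoxy]benzene (hexadeca-O-methyl ether of the target) | COc1cc(OC)c(Oc2cc(OC)c(Oc3cc(OC)c(OC)c(OC)c3Oc4cc(OC)c(Oc5cc(OC)c(OC)c(OC)c5Oc6cc(OC)c(OC)c(OC)c6)c(OC)c4)c(OC)c2)c(OC)c1 | intermediate
38 | CNP0114537.0, the hexadecaphenol in which every methoxy group of 37 is a hydroxyl | Oc1cc(O)c(Oc2cc(O)c(Oc3cc(O)c(O)c(O)c3Oc3cc(O)c(Oc4cc(O)c(O)c(O)c4Oc4cc(O)c(O)c(O)c4)c(O)c3)c(O)c2)c(O)c1 | target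

Total step count: 19. Longest linear sequence: 16 steps (steps 1–5 and 9–19); steps 6–8 form the cyclobutenone branch.

Steps most likely to fail

1. Step 9. The aryloxyalkyne is a weaker nucleophile than the alkyl and silyl ynol ethers normally used, so its cycloaddition to the vinylketene may lose against ketene dimerisation, re-closure to the cyclobutenone and thermal decay of the alkyne. The fallback uses known chemistry and makes the ring E–ring F ether by coupling instead. It sets out from phenol 6, which is joined to commercial 5-bromo-1,2,3-trimethoxybenzene by Ullmann etherification (CuI, picolinic acid, K3PO4, DMSO, 100 °C). In this pairing the hindered ring is the phenol and the bromide is unhindered. The product is 23 itself, so the route is rejoined at 23 and steps 4–10 fall away; this fallback makes no new compound (F0).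

2. Step 12 (the same holds for its repeat, step 16). Substitution at a carbon flanked by two methoxy groups may be slow, so that protodebromination of 25 and oxidative loss of the electron-rich phenol compete. The fallback reverses the polarity of the coupling so that the doubly ortho-substituted ring becomes the phenol. It sets out from 24. Triflation (Tf2O, pyridine, CH2Cl2, 0 °C) should give 3,4,5-trimethoxy-2-(3,4,5-trimethoxyphenoxy)phenyl trifluoromethanesulfonate F1. Palladium-catalysed borylation (B2(OH)4, Pd(OAc)2, XPhos, KOAc, EtOH, 80 °C) should then give [3,4,5-trimethoxy-2-(3,4,5-trimethoxyphenoxy)phenyl]boronic acid F2. Chan–Lam coupling of F2 with commercial syringaldehyde (Cu(OAc)2, pyridine, 4 Å molecular sieves, air, CH2Cl2, rt) should give aldehyde 26, where the route is rejoined.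

3. Step 19. Cleavage of sixteen ethers may stop at partly methylated mixtures, and the electron-rich product may oxidise in air during aqueous work-up and chromatography. The fallback reaches the target through a stable, purifiable derivative. It sets out from 37: after the BBr3 treatment the crude polyphenol is not isolated but acetylated directly (Ac2O, pyridine, DMAP, rt) to the hexadecaacetate of the target F3, which can be purified on silica, with under-cleaved material separated and resubmitted. Acid-catalysed methanolysis (HCl generated from AcCl, degassed MeOH, rt, under Ar) should then release 38, with evaporation as the only work-up.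

Further compounds
F0 | step 9 | none | none
F1 | step 12 | 3,4,5-trimethoxy-2-(3,4,5-trimethoxyphenoxy)phenyl trifluoromethanesulfonate | O=S(=O)(Oc1cc(OC)c(OC)c(OC)c1Oc2cc(OC)c(OC)c(OC)c2)C(F)(F)F
F2 | step 12 | [3,4,5-trimethoxy-2-(3,4,5-trimethoxyphenoxy)phenyl]boronic acid | OB(O)c1cc(OC)c(OC)c(OC)c1Oc2cc(OC)c(OC)c(OC)c2
F3 | step 19 | hexadecaacetate of the target | CC(=O)Oc1cc(OC(C)=O)c(Oc2cc(OC(C)=O)c(Oc3cc(OC(C)=O)c(OC(C)=O)c(OC(C)=O)c3Oc4cc(OC(C)=O)c(Oc5cc(OC(C)=O)c(OC(C)=O)c(OC(C)=O)c5Oc6cc(OC(C)=O)c(OC(C)=O)c(OC(C)=O)c6)c(OC(C)=O)c4)c(OC(C)=O)c2)c(OC(C)=O)c1
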